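At early times double product appears with a lag in the summer run, 6% after 3.00 min against 30% after 10.0 min, so the starting material seems to take reagent in two steps, first to a mono adduct and then to double product.

| flask | starting material | reagent | temperature | remark | time |
|---|---|---|---|---|---|
| summer | 17 mM | 44.2 mM | 90 °C | run made earlier |  |
| dawn | 68 mM | 44.2 mM | 102 °C | run made earlier |  |
| midnight | 34 mM | 88 mM | 90 °C | run made earlier |  |
| delta | 34 mM | 44.2 mM | 95 °C |  | 1.0 h |
| alpha | 34 mM | 44.2 mM | 110 °C |  | 1.0 h |

- summer (time / min: double product / %): 3.00: 6; 4.00: 10; 6.00: 17; 10.0: 30; 15.0: 45; 25.0: 59; 40.0: 67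
- dawn (time / min: double product / %): 5.00: 15; 10.0: 19; 15.0: 19; 20.0: 21; 25.0: 17; 30.0: 13; 40.0: 16
- midnight (time / min: double product / %): 3.00: 17; 10.0: 53; 15.0: 63; 25.0: 71; 40.0: 73

(standard deviation of a reading: 1.5 percentage points)

- the flask that comes out highest in amount of double product, in percent of the starting material charged, or "all alike" when all lie within 1.5 percentage points (delta / alpha / all alike)
- double product at the end, in percent of the starting material charged, delta
- double product at the end, in percent of the starting material charged, alpha



Two extreme versions of delta can be solved in the head by counting reagent. Full conversion to double product needs 68.0 mM of reagent, more than the 44.2 mM charged, which makes reagent the limiting reagent. If mono adduct takes reagent at once, double product reaches the reagent ceiling Y, the reagent charged divided by the reagent that full conversion needs, 65.0%. If mono adduct reacts after the starting material is gone, 34 mM of reagent goes first and the remaining 10.2 mM gives a floor of 30.0%.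

Delta lies between these while reagent enters nothing else, yet the summer run reads 67% at its end, less than its Y of 130%, so some further loss is at work. The dawn run, at a temperature between delta's and alpha's, has a Y of 32.5%, and its readings from 10.0 min onward average 0.538 of that. Y holds no temperature, but the share may depend on it; my own reckoning simply assumes the share read in the dawn run for both flasks and gives about 35.0% for each, so on that assumption the two come out alike.

The forecast differs: 37% (31% to 44%) for delta, 44% (36% to 52%) for alpha, and alpha highest, on the ground that “the main reaction gains more with temperature”.

Delta ends at 38.4% and alpha at 38.9%, a gap of 0.5 percentage points, less than the margin, so the answer is all alike.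

    reagent + double product → triple product (k = 0.00151 M⁻¹ s⁻¹, Ea = 98.0 kJ mol⁻¹)
    double product ⇌ isomer of the product (K = 0.510, k = 7.73 × 10⁻⁴ s⁻¹, Ea = 107 kJ mol⁻¹, ΔH = −64.0 kJ mol⁻¹)
    reagent + mono adduct → double product (k = 0.269 M⁻¹ s⁻¹, Ea = 51.0 kJ mol⁻¹)
    starting material + reagent → mono adduct (k = 0.0732 M⁻¹ s⁻¹, Ea = 55.0 kJ mol⁻¹)
    (constants at 110 °C)

Beside its double product, alpha holds 19.8% of isomer of the product at the end. Counted in units of Y, with mono adduct at its one reagent and triple product at its three, alpha's products add to 65.0% against a Y of 65.0%. The neighbour of alpha with 85 mM of starting material has a Y of 26.0%, keeps 0% of its reagent, gives 11.7% double product, and its products add to 26.0%.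

The earlier runs and the new flask are simulated from invented constants; the scatter is artificial.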